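If a first-order and a second-order step draw on the same substrate, the ratio of their rates is proportional to the substrate concentration, so a larger charge should favour the second step. Here single ring is the product of the first-order step, and open dimer, which closes to ring dimer, is the product of the second-order step.

| setting | noon | dawn | flask |
|---|---|---|---|
| substrate | 0.45 M | 1.8 M | 0.90 M |
| remark | run made earlier | run made earlier |  |
| time |  |  | 40 h |

| run | time / h | substrate / % | single ring / % | ring dimer / % |
|---|---|---|---|---|
| noon | 6.00 | 1 | 77 | 9 |
| noon | 12.0 | 4 | 81 | 11 |
| noon | 20.0 | 2 | 83 | 10 |
| noon | 25.0 | 0 | 86 | 12 |
| noon | 30.0 | 2 | 84 | 14 |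
| noon | 40.0 | 0 | 88 | 13 |
| dawn | 3.00 | 0 | 46 | 32 |
| dawn | 5.00 | 6 | 49 | 27 |
| dawn | 8.00 | 0 | 59 | 29 |
| dawn | 15.0 | 1 | 57 | 32 |
| dawn | 25.0 | 0 | 57 | 30 |
| dawn | 40.0 | 0 | 57 | 29 |

(each reading ± 2 percentage points)

- the state of affairs at 40 h: stopped, and by what, or still going (all of the substrate has reacted / forward and back rates have come level / it is still moving)
- part of the substrate gone at 40 h
- the single ring standing at 40 h, as a percentage of the substrate charged
- the ring dimer standing at 40 h, as a percentage of the substrate charged

- percentages count the substrate that a species holds: one open dimer or ring dimer or side product counts as two
- percentages count the substrate that a species holds: one open trimer counts as three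
- the numbers in the tables scatter by 2 percentage points (one standard deviation)
- what may be going on: substrate -> single ring; 2 substrate -> open dimer; substrate + open dimer -> open trimer; open dimer -> ring dimer; substrate <-> dormant form; substrate + single ring -> side product
- the reaction counts as stopped when no species that holds the substrate changes by six tenths of a point or more over the second half of the time

We carry one quantity, the split: ring dimer over single ring, both as fractions of the charge, at the end of a run. It is a selectivity between the two routes. The last readings of substrate are 0 % in the noon run and 0 % in the dawn run, within the scatter of 2 percentage points. The flask's charge of 0.90 M lies between theirs, so we expect its substrate to read as low at 40 h.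

The last three readings of each run are level within the scatter, so we pool them. They give a split of 0.151 at noon and 0.532 at dawn. Read across the two charges, the split grows as the charge to the power 0.908, and this power carries the scatter of the readings. For the flask, that rule gives 0.284, our estimate of the split of this flask.

The forecast says all of the substrate has reacted, with 99.5 % of the substrate gone, 74 % single ring (69 % to 78 %) and 21 % ring dimer (17 % to 25 %), on the ground that “single ring is first order, while the dimer route is second order”.

The flask gives: all of the substrate has reacted, with 100 % gone, 73.1 % single ring and 19.5 % ring dimer.

    substrate → single ring (k = 0.0542 min⁻¹)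
    2 substrate → open dimer (k = 0.0565 M⁻¹ min⁻¹)
    substrate + open dimer → open trimer (k = 0.0477 M⁻¹ min⁻¹)
    open dimer → ring dimer (k = 0.0745 min⁻¹)
    substrate ⇌ dormant form (K = 6.40, k = 0.180 min⁻¹)
    substrate + single ring → side product (k = 0.00505 M⁻¹ min⁻¹)

The flask's split is 0.267 against our 0.284, and a neighbour flask charged with 1.5 M ends at 0.422 against 0.451 from the same rule. In the flask, substrate is used by the step to single ring at 0.53 times the rate of the step to open dimer at the start, but at 12 times that rate at 1.20 h. At 4.00 h the flask holds 19.3 % ring dimer.

All runs stem from a simulated flask from invented constants; the scatter is artificial.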